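**Assumption:** the SMILES descriptors are taken literally. They define a cis-fused decalin, (3S,5R,9R,10R) in drimane numbering, so polyene cyclisations that give the trans skeleton are not used. The route is a design from first principles and has not been run.

**Retrosynthetic overview**
1. The C11–O–aryl bond comes from a Mitsunobu reaction of isofraxidin with the homoallylic alcohol; the exocyclic C=CH2 comes from the C8 ketone by a non-basic methylenation.
2. C9–CH2OH comes from hydroxymethylation of the C8/C9 silyl enol ether on the convex face; the angular methyl comes from cuprate 1,4-addition to a Δ9(10)-8-octalone, which gives the cis ring fusion.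
3. The octalone comes from Birch reduction and hydrolysis of (S)-6-methoxy-1,1-dimethyl-2-tetralol; C3 is set by CBS reduction, the gem-dimethyl group by double methylation of 6-methoxy-2-tetralone.
4. No carbocycle is built: ring A is the saturated ring and ring B the dearomatised anisole ring of the tetralone; the coumarin arrives intact with isofraxidin.
5. Stereocentres are set in the order C3 → C5 → C10 → C9 (drimane numbering).

**Route**

Step 1
Reactants: 1 6-methoxy-3,4-dihydronaphthalen-2(1H)-one; 2 iodomethane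
Product: 4 6-methoxy-1,1-dimethyl-3,4-dihydronaphthalen-2(1H)-one, via monomethyl tetralone 3 (not isolated)
Conditions: NaH (2.2 equiv), MeI (2.3 equiv), THF, 0 °C → rt
Reagents that add atoms: iodomethane, CI
Why: Double enolate C-alkylation: C1 is both benzylic and α to the ketone, so it is deprotonated and methylated twice before C3 reacts; no stereocentre is formed.

Step 2
Reactants: 4 6-methoxy-1,1-dimethyl-3,4-dihydronaphthalen-2(1H)-one
Product: 5 (2S)-6-methoxy-1,1-dimethyl-1,2,3,4-tetrahydronaphthalen-2-ol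
Conditions: (R)-2-methyl-CBS-oxazaborolidine (10 mol %), BH3·SMe2, THF, −20 °C; MeOH
Reagents that add atoms: none
Why: Corey–Bakshi–Shibata reduction: the quaternary benzylic carbon acts as the large and the ring CH2 as the small substituent, so the (R)-catalyst delivers hydride to the face that gives the (S)-carbinol, which becomes C3 of the target.

Step 3
Reactants: 5 (2S)-6-methoxy-1,1-dimethyl-1,2,3,4-tetrahydronaphthalen-2-ol
Product: 8 (4aR,6S)-6-hydroxy-5,5-dimethyl-4,4a,5,6,7,8-hexahydronaphthalen-2(3H)-one, via Birch dihydroanisole 6 (not isolated), via deconjugated enone 7 (not isolated)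
Conditions: Li, NH3(l), t-BuOH, THF, −78 → −33 °C; NH4Cl; then 2 M HCl, MeOH, rt
Reagents that add atoms: water, O
Why: Birch reduction gives the 2,5-dihydroanisole, acid hydrolysis of the enol ether gives the β,γ-enone and acid-catalysed double-bond migration gives the conjugated octalone, whose new C4a–H centre is set by axial γ-protonation and thermodynamic equilibration relative to C6 (ring A chair with equatorial OH, H4a trans to OH; the preference is expected to be moderate, so the minor 4a-epimer is separated and re-equilibrated).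

Step 4
Reactants: 8 (4aR,6S)-6-hydroxy-5,5-dimethyl-4,4a,5,6,7,8-hexahydronaphthalen-2(3H)-one; 9 acetic anhydride
Product: 10 (2S,8aR)-1,1-dimethyl-6-oxo-1,2,3,4,6,7,8,8a-octahydronaphthalen-2-yl acetate
Conditions: Ac2O, pyridine, DMAP (cat.), CH2Cl2, rt
Reagents that add atoms: acetic anhydride, CC(=O)OC(C)=O
Why: DMAP-catalysed acylation of the hindered secondary alcohol; no stereocentre is touched and the acetate of the target is now in place.

Step 5
Reactants: 10 (2S,8aR)-1,1-dimethyl-6-oxo-1,2,3,4,6,7,8,8a-octahydronaphthalen-2-yl acetate; 11 methyllithium; 12 chlorotrimethylsilane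
Product: 13 (2S,4aR,8aR)-1,1,4a-trimethyl-6-[(trimethylsilyl)oxy]-1,2,3,4,4a,7,8,8a-octahydronaphthalen-2-yl acetate
Conditions: MeLi/CuI (2:1, Me2CuLi, 2.5 equiv), TMSCl (5 equiv), THF/Et2O, −78 → −40 °C; Et3N, pH 8 buffer
Reagents that add atoms: methyllithium (delivered as Me2CuLi), [Li]C; chlorotrimethylsilane, C[Si](C)(C)Cl
Why: TMSCl-accelerated Gilman cuprate 1,4-addition: methyl adds to C4a on the face of the ring-fusion hydrogen (the usual cis selectivity of octalones with a ring-fusion β-carbon, reinforced here because the trans mode is syn-axial to the axial C1 methyl), which sets the quaternary centre (4aR) and the cis ring fusion while the acetate is inert at −78 °C.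

Step 6
Reactants: 13 (2S,4aR,8aR)-1,1,4a-trimethyl-6-[(trimethylsilyl)oxy]-1,2,3,4,4a,7,8,8a-octahydronaphthalen-2-yl acetate; 14 formaldehyde
Product: 15 (2S,4aR,5R,8aR)-5-(hydroxymethyl)-1,1,4a-trimethyl-6-oxodecahydronaphthalen-2-yl acetate
Conditions: 37 % aq. HCHO, Yb(OTf)3 (10 mol %), THF, rt
Reagents that add atoms: formaldehyde, C=O
Why: Lewis-acid-catalysed Mukaiyama aldol with aqueous formaldehyde (Kobayashi hydroxymethylation): the electrophile is expected to enter C5 of the cis-fused enol ether axially on the convex face, anti to the C4a–C4 bond and away from ring A with its gem-dimethyl group, which places CH2OH cis to the angular methyl (5R) under neutral, non-epimerising conditions.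

Step 7
Reactants: 15 (2S,4aR,5R,8aR)-5-(hydroxymethyl)-1,1,4a-trimethyl-6-oxodecahydronaphthalen-2-yl acetate; 16 dibromomethane
Product: 17 (2S,4aR,5R,8aR)-5-(hydroxymethyl)-1,1,4a-trimethyl-6-methylidenedecahydronaphthalen-2-yl acetate
Conditions: Zn, CH2Br2, TiCl4 (preformed Lombardo reagent, 3 equiv), THF/CH2Cl2, 0 °C → rt
Reagents that add atoms: dibromomethane, BrCBr
Why: Takai–Lombardo methylenation: the non-basic Zn/Ti methylene reagent converts the ketone into the exocyclic alkene without enolisation, retro-aldol cleavage or attack on the acetate, so the α-centre (5R) is kept.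

Step 8
Reactants: 17 (2S,4aR,5R,8aR)-5-(hydroxymethyl)-1,1,4a-trimethyl-6-methylidenedecahydronaphthalen-2-yl acetate; 18 isofraxidin (7-hydroxy-6,8-dimethoxy-2H-chromen-2-one)
Product: 19 (2S,4aR,5R,8aR)-5-{[(6,8-dimethoxy-2-oxo-2H-chromen-7-yl)oxy]methyl}-1,1,4a-trimethyl-6-methylidenedecahydronaphthalen-2-yl acetate
Conditions: PPh3, DIAD, THF, 0 → 45 °C
Reagents that add atoms: isofraxidin, COc1cc2ccc(=O)oc2c(OC)c1O
Why: Mitsunobu etherification: the acidic 7-OH of isofraxidin displaces the activated primary alcohol by SN2 at CH2, so no stereocentre is involved and the acetate and the lactone are untouched.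

**Compound list**
1 | 6-methoxy-3,4-dihydronaphthalen-2(1H)-one (6-methoxy-2-tetralone) | COc1ccc2c(c1)CCC(=O)C2 | starting material
2 | iodomethane | CI | starting material
3 | 6-methoxy-1-methyl-3,4-dihydronaphthalen-2(1H)-one (racemic, not isolated) | COc1ccc2c(c1)CCC(=O)C2C | intermediate
4 | 6-methoxy-1,1-dimethyl-3,4-dihydronaphthalen-2(1H)-one | COc1ccc2c(c1)CCC(=O)C2(C)C | intermediate
5 | (2S)-6-methoxy-1,1-dimethyl-1,2,3,4-tetrahydronaphthalen-2-ol | COc1ccc2c(c1)CC[C@H](O)C2(C)C | intermediate
6 | (2S)-6-methoxy-1,1-dimethyl-1,2,3,4,5,8-hexahydronaphthalen-2-ol (not isolated) | COC1=CCC2=C(C1)CC[C@H](O)C2(C)C | intermediate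
7 | (6S)-6-hydroxy-5,5-dimethyl-3,4,5,6,7,8-hexahydronaphthalen-2(1H)-one (not isolated) | O=C1CCC2=C(C1)CC[C@H](O)C2(C)C | intermediate
8 | (4aR,6S)-6-hydroxy-5,5-dimethyl-4,4a,5,6,7,8-hexahydronaphthalen-2(3H)-one | O=C1CC[C@H]2C(C)(C)[C@@H](O)CCC2=C1 | intermediate
9 | acetic anhydride | CC(=O)OC(C)=O | starting material
10 | (2S,8aR)-1,1-dimethyl-6-oxo-1,2,3,4,6,7,8,8a-octahydronaphthalen-2-yl acetate | O=C1CC[C@H]2C(C)(C)[C@@H](OC(C)=O)CCC2=C1 | intermediate
11 | methyllithium | [Li]C | starting material
12 | chlorotrimethylsilane | C[Si](C)(C)Cl | starting material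
13 | (2S,4aR,8aR)-1,1,4a-trimethyl-6-[(trimethylsilyl)oxy]-1,2,3,4,4a,7,8,8a-octahydronaphthalen-2-yl acetate | C1=C(O[Si](C)(C)C)CC[C@H]2C(C)(C)[C@@H](OC(C)=O)CC[C@@]12C | intermediate
14 | formaldehyde | C=O | starting material
15 | (2S,4aR,5R,8aR)-5-(hydroxymethyl)-1,1,4a-trimethyl-6-oxodecahydronaphthalen-2-yl acetate | O=C1CC[C@H]2C(C)(C)[C@@H](OC(C)=O)CC[C@@]2(C)[C@@H]1CO | intermediate
16 | dibromomethane | BrCBr | starting material
17 | (2S,4aR,5R,8aR)-5-(hydroxymethyl)-1,1,4a-trimethyl-6-methylidenedecahydronaphthalen-2-yl acetate | C=C1CC[C@H]2C(C)(C)[C@@H](OC(C)=O)CC[C@@]2(C)[C@@H]1CO | intermediate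
18 | isofraxidin (7-hydroxy-6,8-dimethoxy-2H-chromen-2-one) | COc1cc2ccc(=O)oc2c(OC)c1O | starting material
19 | (2S,4aR,5R,8aR)-5-{[(6,8-dimethoxy-2-oxo-2H-chromen-7-yl)oxy]methyl}-1,1,4a-trimethyl-6-methylidenedecahydronaphthalen-2-yl acetate | C=C1CC[C@H]2C(C)(C)[C@@H](OC(C)=O)CC[C@@]2(C)[C@@H]1COc1c(OC)cc2ccc(=O)oc2c1OC | target

**Step count:** 8 steps in total; longest linear sequence 8 steps (from 6-methoxy-2-tetralone; isofraxidin is used as purchased).

**Three steps most likely to fail**

Step 6 (facial selectivity at C5 of the enol ether; the convex-face argument is a conformational prediction, and the wanted epimer may be the less stable one). The fallback sets out from 13 and reverses the order of bond formation at this carbon. Eschenmoser's salt (CH2=NMe2+ I−, CH2Cl2) gives the Mannich base F1. MeI gives the methiodide F2, and NaHCO3 eliminates it to the α-methylene ketone F3. Copper-catalysed conjugate borylation (B2pin2, CuCl, NaOt-Bu, DPEphos, MeOH, THF) gives the boryl ketone F4. Here the C5 hydrogen, not the carbon substituent, is delivered to the enolate on the face that electrophiles prefer, so the CH2 group ends on the opposite face to the one the aldol gave. Oxidation of the C–B bond with NaBO3·4H2O (THF/H2O) comes back to the route at 15.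

Step 7 (the β-hydroxy ketone may dehydrate, undergo retro-aldol loss of formaldehyde or epimerise before it is methylenated). The fallback sets out from 15 and replaces carbonyl methylenation by a Peterson addition–elimination. Me3SiCH2Li/CeCl3 (THF, −78 °C, non-basic organocerium 1,2-addition) gives the β-hydroxysilane F5. Acid-induced elimination (aq. HF, MeCN) comes back to the route at 17.

Step 8 (a β-branched primary alcohol and a phenol flanked by two methoxy groups may make the Mitsunobu reaction stall). The fallback sets out from 17 and separates activation from displacement. MsCl, Et3N (CH2Cl2, 0 °C) gives the mesylate F6. SN2 displacement with the caesium phenoxide of 18 (Cs2CO3, DMF, 70 °C) comes back to the route at 19.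

**Further compounds**
F1 | step 6 | (2S,4aR,8aR)-5-[(dimethylamino)methyl]-1,1,4a-trimethyl-6-oxodecahydronaphthalen-2-yl acetate (C5 epimers) | O=C1CC[C@H]2C(C)(C)[C@@H](OC(C)=O)CC[C@@]2(C)C1CN(C)C
F2 | step 6 | {[(4aR,6S,8aR)-6-acetoxy-5,5,8a-trimethyl-2-oxodecahydronaphthalen-1-yl]methyl}trimethylammonium iodide (C1 epimers) | O=C1CC[C@H]2C(C)(C)[C@@H](OC(C)=O)CC[C@@]2(C)C1C[N+](C)(C)C.[I-]
F3 | step 6 | (2S,4aR,8aR)-1,1,4a-trimethyl-5-methylidene-6-oxodecahydronaphthalen-2-yl acetate | O=C1CC[C@H]2C(C)(C)[C@@H](OC(C)=O)CC[C@@]2(C)C1=C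
F4 | step 6 | (2S,4aR,5S,8aR)-1,1,4a-trimethyl-6-oxo-5-[(4,4,5,5-tetramethyl-1,3,2-dioxaborolan-2-yl)methyl]decahydronaphthalen-2-yl acetate | O=C1CC[C@H]2C(C)(C)[C@@H](OC(C)=O)CC[C@@]2(C)[C@@H]1CB3OC(C)(C)C(C)(C)O3
F5 | step 7 | (2S,4aR,5R,8aR)-6-hydroxy-5-(hydroxymethyl)-1,1,4a-trimethyl-6-[(trimethylsilyl)methyl]decahydronaphthalen-2-yl acetate (C6 epimers) | C[Si](C)(C)CC1(O)CC[C@H]2C(C)(C)[C@@H](OC(C)=O)CC[C@@]2(C)[C@@H]1CO
F6 | step 8 | (2S,4aR,5R,8aR)-5-[(methanesulfonyloxy)methyl]-1,1,4a-trimethyl-6-methylidenedecahydronaphthalen-2-yl acetate | C=C1CC[C@H]2C(C)(C)[C@@H](OC(C)=O)CC[C@@]2(C)[C@@H]1COS(C)(=O)=O
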